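**Plan** (target numbered as a chromene: O1, C2, C3, C4, C4a, C5, C6, C7, C8, C8a)
- Cuts: the dihydropyranone at C2–C3 and C4a–C8a (plus O1–C8a) into a β-diketone, acetaldehyde and an acid chloride; the carbocycle at C7–C8 (Dieckmann); the quaternary C6 into prenyl bromide, a cyclobutylmethyl iodide and methyl acetoacetate.
- Enabling feature: C3 and C4a are the γ- and central carbons of one 1,3-diketone (C4 and the C5 carbonyl). O1 lies between an aldehyde-level carbon (C2) and an acyl-level carbon (C8a). Quaternary C6 has no hydrogen, so the dienolate can only extend toward C3.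
- Forward: verbenone → cyclobutylmethyl iodide → alkylated acetoacetate → quaternary C6 → β-diketone → bis-silyl dienol ether. Then a three-component assembly of the pyranone ring, Dieckmann closure of the carbocycle, and ester cleavage.
- Stereochemistry: cyclobutane from (−)-verbenone; C6 from a valine-ester lithio-enamine alkylation; benzylic centre from alkaloid-mediated opening of 3-phenylglutaric anhydride; C2 from a titanium–BINOL aldol, with C3 anti to it.
- Building the pyranone before the carbocycle fixes which oxygen of the later trione carries the heterocycle.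

Key step: step 13

Remark: the target is treated as the enol tautomer drawn; its β-triketone tautomers interconvert and no step depends on which is present.

**Step 1**
Reactants: 1 (1S,5S)-(−)-verbenone
Product: 2 (1S,3R)-3-acetyl-2,2-dimethylcyclobutane-1-carboxylic acid (cis-pinononic acid)
Conditions: RuCl3 (cat.), NaIO4, CCl4/MeCN/H2O, rt
Reagents that add atoms: sodium periodate [Na+].[O-]I(=O)(=O)=O; water O
Why: Oxidative cleavage of the enone C=C by RuO4 formed catalytically, with loss of the CH carbon as CO2, should leave both ring stereocentres untouched, so the cis relation comes from the bicycle.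

**Step 2**
Reactants: 2 (1S,3R)-3-acetyl-2,2-dimethylcyclobutane-1-carboxylic acid
Product: 3 methyl (1S,3R)-3-acetyl-2,2-dimethylcyclobutane-1-carboxylate
Conditions: MeI, K2CO3, DMF, rt
Reagents that add atoms: iodomethane CI
Why: O-alkylation of the carboxylate (SN2) masks the acid for the methylenation under conditions too mild to enolize the ring carbon beside the acetyl group.

**Step 3**
Reactants: 3 methyl (1S,3R)-3-acetyl-2,2-dimethylcyclobutane-1-carboxylate
Product: 4 methyl (1S,3S)-2,2-dimethyl-3-(prop-1-en-2-yl)cyclobutane-1-carboxylate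
Conditions: Zn, CH2Br2, TiCl4, THF/CH2Cl2, 0 °C to rt
Reagents that add atoms: dibromomethane BrCBr
Why: Takai–Lombardo methylenation converts the ketone and not the ester, and the non-basic reagent should not epimerize the ring carbon α to the acetyl group, so the cis relation is kept.

**Step 4**
Reactants: 4 methyl (1S,3S)-2,2-dimethyl-3-(prop-1-en-2-yl)cyclobutane-1-carboxylate
Product: 5 [(1S,3S)-2,2-dimethyl-3-(prop-1-en-2-yl)cyclobutyl]methanol
Conditions: LiAlH4, Et2O, 0 °C
Reagents that add atoms: none
Why: Hydride reduction of the ester to the primary alcohol leaves the 1,1-disubstituted alkene and both stereocentres untouched.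

**Step 5**
Reactants: 5 [(1S,3S)-2,2-dimethyl-3-(prop-1-en-2-yl)cyclobutyl]methanol
Product: 6 (1S,3S)-1-(iodomethyl)-2,2-dimethyl-3-(prop-1-en-2-yl)cyclobutane
Conditions: I2, PPh3, imidazole, CH2Cl2, 0 °C to rt
Reagents that add atoms: iodine II
Why: Appel-type iodination proceeds by SN2 displacement of the oxyphosphonium group, so no cyclobutylcarbinyl cation forms and the ring cannot rearrange.

**Step 6**
Reactants: 6 (1S,3S)-1-(iodomethyl)-2,2-dimethyl-3-(prop-1-en-2-yl)cyclobutane, 7 methyl acetoacetate
Product: 8 methyl 2-{[(1R,3S)-2,2-dimethyl-3-(prop-1-en-2-yl)cyclobutyl]methyl}-3-oxobutanoate (both C2 epimers)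
Conditions: NaH, 7 (excess), THF/DMF, 0 to 60 °C
Reagents that add atoms: none
Why: C-alkylation of the sodium enolate of a β-keto ester (SN2) installs the hindered substituent first; the new centre is a mixture that is erased in step 8.

**Step 7**
Reactants: 8 methyl 2-{[(1R,3S)-2,2-dimethyl-3-(prop-1-en-2-yl)cyclobutyl]methyl}-3-oxobutanoate, 9 tert-butyl L-valinate
Product: 10 methyl (2Z)-3-{[(2S)-1-tert-butoxy-3-methyl-1-oxobutan-2-yl]amino}-2-{[(1R,3S)-2,2-dimethyl-3-(prop-1-en-2-yl)cyclobutyl]methyl}but-2-enoate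
Conditions: BF3·OEt2 (cat.), toluene, reflux, Dean–Stark
Reagents that add atoms: none
Why: Condensation of the ketone with the amino ester gives the hydrogen-bonded Z enamino ester, and both C2 epimers of 8 converge on it.

**Step 8**
Reactants: 10 the Z enamino ester, 11 prenyl bromide (1-bromo-3-methylbut-2-ene)
Product: 13 methyl (2R)-2-acetyl-2-{[(1R,3S)-2,2-dimethyl-3-(prop-1-en-2-yl)cyclobutyl]methyl}-5-methylhex-4-enoate, via alkylated ketimine 12 (not isolated)
Conditions: LDA, toluene, HMPA, −78 °C; 11, −78 to −20 °C; then 10% aq. citric acid, rt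
Reagents that add atoms: water O
Why: Alkylation of the chelated lithio-enamine of a valine ester is a known auxiliary method for α,α-dialkyl β-keto esters, in which the isopropyl group shields one face and the solvent/additive pair (toluene/HMPA as against THF alone) selects the face, here chosen to give the R centre; mild hydrolysis then frees the ketone and the auxiliary.

**Step 9**
Reactants: 13 the quaternary β-keto ester, 14 N-methoxy-N-methylpropanamide
Product: 15 methyl (2R)-2-{[(1R,3S)-2,2-dimethyl-3-(prop-1-en-2-yl)cyclobutyl]methyl}-2-(3-methylbut-2-en-1-yl)-3,5-dioxoheptanoate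
Conditions: LDA, THF, −78 °C; 14, −78 to 0 °C; aq. NH4Cl
Reagents that add atoms: none
Why: Claisen-type acylation of the lithium enolate of the acetyl CH3, the only enolizable position, with a Weinreb amide stops at the chelated mono-adduct and gives the 1,3-diketone on work-up.

**Step 10**
Reactants: 15 the 3,5-dioxoheptanoate
Product: 16 methyl (2R)-2-{[(1R,3S)-2,2-dimethyl-3-(prop-1-en-2-yl)cyclobutyl]methyl}-2-(3-methylbut-2-en-1-yl)-3,5-bis(trimethylsilyloxy)hepta-3,5-dienoate (enol geometries mixed)
Conditions: LDA (2.2 equiv), THF, −78 °C; TMSCl, −78 to 0 °C; non-aqueous work-up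
Reagents that add atoms: chlorotrimethylsilane C[Si](C)(C)Cl
Why: Dianion formation (central carbon, then C6, because quaternary C2 blocks the other side) and double O-silylation give the 1,3-bis(silyloxy)diene that is nucleophilic at its terminal carbon.

**Step 11**
Reactants: 17 3-phenylglutaric anhydride, 18 allyl alcohol
Product: 19 (3S)-5-oxo-3-phenyl-5-(prop-2-en-1-yloxy)pentanoic acid
Conditions: quinidine (1.1 equiv), 18 (3 equiv), toluene, −55 °C; dilute HCl wash
Reagents that add atoms: none
Why: Alkaloid-mediated desymmetrizing alcoholysis delivers the alcohol to one enantiotopic carbonyl of the prochiral anhydride; quinine gives the antipode, so the alkaloid is the one that leads to the S acid.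

**Step 12**
Reactants: 19 the S hemiester
Product: 20 prop-2-en-1-yl (3R)-5-chloro-5-oxo-3-phenylpentanoate
Conditions: (COCl)2, DMF (cat.), CH2Cl2, 0 °C to rt; used crude
Reagents that add atoms: oxalyl chloride O=C(Cl)C(=O)Cl
Why: Vilsmeier-type activation converts the acid to the acid chloride without touching the allyl ester or the remote stereocentre (the descriptor changes by priority only).

**Step 13**
Reactants: 16 the bis(silyloxy)diene (1.1 equiv), 21 acetaldehyde, 20 the acid chloride
Product: 24 methyl (2R)-2-{[(1R,3S)-2,2-dimethyl-3-(prop-1-en-2-yl)cyclobutyl]methyl}-3-{(2R,3R)-2,3-dimethyl-4-oxo-6-[(2S)-4-oxo-2-phenyl-4-(prop-2-en-1-yloxy)butyl]-3,4-dihydro-2H-pyran-5-yl}-2-(3-methylbut-2-en-1-yl)-3-oxopropanoate, via silyl aldol adduct 22 (not isolated), via C-acylated triketone 23 (not isolated)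
Conditions: Ti(OiPr)4/(S)-BINOL (20 mol%), 4 Å MS, THF, −78 to −20 °C; then 20, TiCl4, 2,6-di-tert-butylpyridine, CH2Cl2, −78 to 0 °C; then PPTS, CH2Cl2, rt
Reagents that add atoms: none
Why: Proposed new method: a one-pot Maitland–Japp-type union in which titanium-BINOLate-bound acetaldehyde is attacked by the terminal carbon of 16 (vinylogous Mukaiyama aldol; pyranone C2–C3), the remaining enol silane is C-acylated at its central carbon by 20 under TiCl4 (pyranone C5–C6, the later ring-fusion bond), and the freed C2 oxygen adds to the new ketone and loses water. The closest known reaction type is the one-pot Maitland–Japp synthesis of tetrahydro- and dihydropyran-4-ones from a 1,3-bis(silyloxy)diene, an aldehyde under titanium–BINOL catalysis and a second carbonyl electrophile; here an acid chloride replaces the second aldehyde or orthoester. The pyranone ring closes by 6-exo-trig attack of oxygen on the ketone carbonyl, followed by dehydration. C2 is set by the (S)-BINOL–titanium complex, taken as the antipode that directs the diene to the Si face of acetaldehyde; C3 is set anti to it through the open transition state of the Z terminal enol silane, which is also the more stable trans arrangement. The step needs C- over O-acylation and acylation of the titanium enolate in preference to the two alkenes (low temperature and the hindered pyridine should secure this), and ring closure on the new ketone and not on the ketone beside the quaternary carbon (the neopentyl-type hindrance of the latter should secure this).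

**Step 14**
Reactants: 24 the 5-acyl-2,3-dihydropyran-4-one
Product: 25 prop-2-en-1-yl (3S)-3-[(2R,3R,6R)-6-{[(1R,3S)-2,2-dimethyl-3-(prop-1-en-2-yl)cyclobutyl]methyl}-5-hydroxy-2,3-dimethyl-6-(3-methylbut-2-en-1-yl)-4,7-dioxo-3,4,6,7-tetrahydro-2H-chromen-8-yl]-3-phenylpropanoate
Conditions: LiHMDS (1.05 equiv), THF, −78 to 0 °C; pH 4 buffer
Reagents that add atoms: none
Why: Dieckmann condensation through the vinylogous enolate: the CH2 on pyranone C6 is the γ-position of a 1,3-dicarbonyl unit and far more acidic than C3–H, so one equivalent of base should give the extended enolate, which closes 6-exo-trig onto the methyl ester and is pulled forward by the stabilized trione enolate without touching C2 or C3.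

**Step 15**
Reactants: 25 the allyl ester
Product: 26 (3S)-3-[(2R,3R,6R)-6-{[(1R,3S)-2,2-dimethyl-3-(prop-1-en-2-yl)cyclobutyl]methyl}-5-hydroxy-2,3-dimethyl-6-(3-methylbut-2-en-1-yl)-4,7-dioxo-3,4,6,7-tetrahydro-2H-chromen-8-yl]-3-phenylpropanoic acid (CNP0103716.3)
Conditions: Pd(PPh3)4 (5 mol%), PhSiH3, CH2Cl2, rt; aqueous work-up at pH 3
Reagents that add atoms: none
Why: Tsuji–Trost-type deallylation, in which zerovalent palladium ionizes the allyl ester and the silane reduces the π-allyl complex to propene, is neutral and free of amines, so the vinylogous ester, the epimerizable C3, the prenyl and isopropenyl groups should survive.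

**Compound list**
1 | (1S,5S)-(−)-verbenone | CC1=CC(=O)[C@H]2C[C@@H]1C2(C)C | starting material
2 | (1S,3R)-3-acetyl-2,2-dimethylcyclobutane-1-carboxylic acid | CC(=O)[C@@H]1C[C@H](C(=O)O)C1(C)C | intermediate
3 | methyl (1S,3R)-3-acetyl-2,2-dimethylcyclobutane-1-carboxylate | CC(=O)[C@@H]1C[C@H](C(=O)OC)C1(C)C | intermediate
4 | methyl (1S,3S)-2,2-dimethyl-3-(prop-1-en-2-yl)cyclobutane-1-carboxylate | C=C(C)[C@@H]1C[C@H](C(=O)OC)C1(C)C | intermediate
5 | [(1S,3S)-2,2-dimethyl-3-(prop-1-en-2-yl)cyclobutyl]methanol | C=C(C)[C@@H]1C[C@H](CO)C1(C)C | intermediate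
6 | (1S,3S)-1-(iodomethyl)-2,2-dimethyl-3-(prop-1-en-2-yl)cyclobutane | C=C(C)[C@@H]1C[C@H](CI)C1(C)C | intermediate
7 | methyl acetoacetate | CC(=O)CC(=O)OC | starting material
8 | methyl 2-{[(1R,3S)-2,2-dimethyl-3-(prop-1-en-2-yl)cyclobutyl]methyl}-3-oxobutanoate (C2 epimers) | C=C(C)[C@@H]1C[C@H](CC(C(C)=O)C(=O)OC)C1(C)C | intermediate
9 | tert-butyl L-valinate | CC(C)[C@H](N)C(=O)OC(C)(C)C | starting material
10 | methyl (2Z)-3-{[(2S)-1-tert-butoxy-3-methyl-1-oxobutan-2-yl]amino}-2-{[(1R,3S)-2,2-dimethyl-3-(prop-1-en-2-yl)cyclobutyl]methyl}but-2-enoate | C=C(C)[C@@H]1C[C@H](C/C(C(=O)OC)=C(\C)N[C@@H](C(C)C)C(=O)OC(C)(C)C)C1(C)C | intermediate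
11 | prenyl bromide | CC(C)=CCBr | starting material
12 | alkylated ketimine: N-[(2S)-1-tert-butoxy-3-methyl-1-oxobutan-2-yl] imine of 13 | C=C(C)[C@@H]1C[C@H](C[C@@](C(C)=N[C@@H](C(C)C)C(=O)OC(C)(C)C)(CC=C(C)C)C(=O)OC)C1(C)C | intermediate
13 | methyl (2R)-2-acetyl-2-{[(1R,3S)-2,2-dimethyl-3-(prop-1-en-2-yl)cyclobutyl]methyl}-5-methylhex-4-enoate | C=C(C)[C@@H]1C[C@H](C[C@@](C(C)=O)(CC=C(C)C)C(=O)OC)C1(C)C | intermediate
14 | N-methoxy-N-methylpropanamide | CCC(=O)N(C)OC | starting material
15 | methyl (2R)-2-{[(1R,3S)-2,2-dimethyl-3-(prop-1-en-2-yl)cyclobutyl]methyl}-2-(3-methylbut-2-en-1-yl)-3,5-dioxoheptanoate | C=C(C)[C@@H]1C[C@H](C[C@@](C(=O)CC(=O)CC)(CC=C(C)C)C(=O)OC)C1(C)C | intermediate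
16 | methyl (2R)-2-{[(1R,3S)-2,2-dimethyl-3-(prop-1-en-2-yl)cyclobutyl]methyl}-2-(3-methylbut-2-en-1-yl)-3,5-bis(trimethylsilyloxy)hepta-3,5-dienoate | C=C(C)[C@@H]1C[C@H](C[C@@](C(O[Si](C)(C)C)=CC(O[Si](C)(C)C)=CC)(CC=C(C)C)C(=O)OC)C1(C)C | intermediate
17 | 3-phenylglutaric anhydride | O=C1CC(c2ccccc2)CC(=O)O1 | starting material
18 | allyl alcohol | C=CCO | starting material
19 | (3S)-5-oxo-3-phenyl-5-(prop-2-en-1-yloxy)pentanoic acid | OC(=O)C[C@@H](CC(=O)OCC=C)c1ccccc1 | intermediate
20 | prop-2-en-1-yl (3R)-5-chloro-5-oxo-3-phenylpentanoate | ClC(=O)C[C@@H](CC(=O)OCC=C)c1ccccc1 | intermediate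
21 | acetaldehyde | CC=O | starting material
22 | silyl aldol adduct: methyl (2R,6R,7R)-2-{[(1R,3S)-2,2-dimethyl-3-(prop-1-en-2-yl)cyclobutyl]methyl}-6-methyl-2-(3-methylbut-2-en-1-yl)-5-oxo-3,7-bis(trimethylsilyloxy)oct-3-enoate | C=C(C)[C@@H]1C[C@H](C[C@@](C(O[Si](C)(C)C)=CC(=O)[C@H](C)[C@@H](C)O[Si](C)(C)C)(CC=C(C)C)C(=O)OC)C1(C)C | intermediate
23 | C-acylated triketone: 22 after loss of the enol silyl group, bearing the (3S)-5-(allyloxy)-5-oxo-3-phenylpentanoyl group on C4 (triketo tautomer drawn) | C=C(C)[C@@H]1C[C@H](C[C@@](C(=O)C(C(=O)C[C@@H](CC(=O)OCC=C)c2ccccc2)C(=O)[C@H](C)[C@@H](C)O[Si](C)(C)C)(CC=C(C)C)C(=O)OC)C1(C)C | intermediate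
24 | methyl (2R)-2-{[(1R,3S)-2,2-dimethyl-3-(prop-1-en-2-yl)cyclobutyl]methyl}-3-{(2R,3R)-2,3-dimethyl-4-oxo-6-[(2S)-4-oxo-2-phenyl-4-(prop-2-en-1-yloxy)butyl]-3,4-dihydro-2H-pyran-5-yl}-2-(3-methylbut-2-en-1-yl)-3-oxopropanoate | C=C(C)[C@@H]1C[C@H](C[C@@](C(=O)C2=C(C[C@@H](CC(=O)OCC=C)c3ccccc3)O[C@H](C)[C@@H](C)C2=O)(CC=C(C)C)C(=O)OC)C1(C)C | intermediate
25 | prop-2-en-1-yl ester of the target acid | C=C(C)[C@@H]1C[C@H](C[C@@]2(CC=C(C)C)C(=O)C([C@@H](CC(=O)OCC=C)c3ccccc3)=C3O[C@H](C)[C@@H](C)C(=O)C3=C2O)C1(C)C | intermediate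
26 | (3S)-3-[(2R,3R,6R)-6-{[(1R,3S)-2,2-dimethyl-3-(prop-1-en-2-yl)cyclobutyl]methyl}-5-hydroxy-2,3-dimethyl-6-(3-methylbut-2-en-1-yl)-4,7-dioxo-3,4,6,7-tetrahydro-2H-chromen-8-yl]-3-phenylpropanoic acid | C=C(C)[C@@H]1C[C@H](C[C@@]2(CC=C(C)C)C(=O)C([C@@H](CC(=O)O)c3ccccc3)=C3O[C@H](C)[C@@H](C)C(=O)C3=C2O)C1(C)C | target

**Count**
Total steps: 15. Longest linear sequence: 13 (steps 1–10 and 13–15).

**Steps most likely to fail**

1. Step 13 (proposed new method). The risks are poor face selectivity on the small aldehyde, poor syn/anti control at C3, O-acylation or Lewis-acid attack on the prenyl and isopropenyl alkenes, and condensation of the alcohol on the wrong ketone. The fallback sets out from 16 and returns at 24 using known reaction types in separate operations. The titanium–BINOL vinylogous aldol with acetaldehyde is run alone and desilylated on acidic work-up to methyl (2R,6R,7R)-2-{[(1R,3S)-2,2-dimethyl-3-(prop-1-en-2-yl)cyclobutyl]methyl}-7-hydroxy-6-methyl-2-(3-methylbut-2-en-1-yl)-3,5-dioxooctanoate F1. Steglich esterification of its hydroxyl with acid 19 (DCC, DMAP) gives the 7-O-acyl diketone F2. A Baker–Venkataraman O-to-C acyl shift (LiHMDS, THF, −78 °C) gives the hydroxy triketone F3, and PPTS cyclodehydration gives 24. The ring oxygen is bound to the correct acyl carbon before any C–C bond to it is made.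

2. Step 14. The risks are proton removal at pyranone C3 instead of the side-chain CH2, which would cause β-elimination of the ring oxygen (ring opening and loss of the C2 configuration) or the alternative ring closure from C3, and slow attack on the hindered ester. The fallback sets out from 24 and returns at 25. Soft enolization (TBSOTf, Et3N, CH2Cl2, −78 °C) gives the extended tert-butyldimethylsilyl dienol ether F4, and fluoride (CsF, DMF, 0 °C) unmasks the dienolate, which closes onto the ester. No base strong enough to remove C3–H is then present.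

3. Step 8. The risks are insufficient facial discrimination with the bulky β-branched substituent, or N- in place of C-alkylation. The fallback sets out from 8 and returns at 13. Palladium-catalysed asymmetric allylic alkylation (Pd2(dba)3, (R,R)-N,N'-bis(2-diphenylphosphinobenzoyl)-1,2-diaminocyclohexane, allyl acetate, tetramethylguanidine, toluene) gives methyl (2R)-2-acetyl-2-{[(1R,3S)-2,2-dimethyl-3-(prop-1-en-2-yl)cyclobutyl]methyl}pent-4-enoate F5. Cross-metathesis of its monosubstituted alkene with 2-methylbut-2-ene (second-generation Hoveyda–Grubbs catalyst, CH2Cl2, 40 °C) gives 13; the hindered 1,1-disubstituted isopropenyl group should not take part.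

**Further compounds**
F1 | step 13 | methyl (2R,6R,7R)-2-{[(1R,3S)-2,2-dimethyl-3-(prop-1-en-2-yl)cyclobutyl]methyl}-7-hydroxy-6-methyl-2-(3-methylbut-2-en-1-yl)-3,5-dioxooctanoate | C=C(C)[C@@H]1C[C@H](C[C@@](C(=O)CC(=O)[C@H](C)[C@@H](C)O)(CC=C(C)C)C(=O)OC)C1(C)C
F2 | step 13 | 7-O-acyl derivative of F1 formed with acid 19 | C=C(C)[C@@H]1C[C@H](C[C@@](C(=O)CC(=O)[C@H](C)[C@@H](C)OC(=O)C[C@@H](CC(=O)OCC=C)c2ccccc2)(CC=C(C)C)C(=O)OC)C1(C)C
F3 | step 13 | hydroxy triketone: F1 bearing the (3S)-5-(allyloxy)-5-oxo-3-phenylpentanoyl group on C4 | C=C(C)[C@@H]1C[C@H](C[C@@](C(=O)C(C(=O)C[C@@H](CC(=O)OCC=C)c2ccccc2)C(=O)[C@H](C)[C@@H](C)O)(CC=C(C)C)C(=O)OC)C1(C)C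
F4 | step 14 | tert-butyldimethylsilyl dienol ether of 24 (silylated on the C5-acyl oxygen, exocyclic C6=CH double bond) | C=C(C)[C@@H]1C[C@H](C[C@@](C(O[Si](C)(C)C(C)(C)C)=C2C(=O)[C@H](C)[C@@H](C)OC2=C[C@@H](CC(=O)OCC=C)c3ccccc3)(CC=C(C)C)C(=O)OC)C1(C)C
F5 | step 8 | methyl (2R)-2-acetyl-2-{[(1R,3S)-2,2-dimethyl-3-(prop-1-en-2-yl)cyclobutyl]methyl}pent-4-enoate | C=C(C)[C@@H]1C[C@H](C[C@@](C(C)=O)(CC=C)C(=O)OC)C1(C)C
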